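**Retrosynthetic overview**
1. The last operation opens both seven-membered rings at once: the C3=C4 alkene (intramolecular Horner–Wadsworth–Emmons) and the C5–O bond (oxa-Michael). This leads back to a monocyclic α-methylene-γ-lactone carrying an alkylidene phosphonoacetate at C5 and a lactol (masked C10 alkoxide plus C3 aldehyde).
2. The acceptor comes from a C5 aldehyde and trimethyl phosphonoacetate (Knoevenagel). The lactol comes from ozonolysis of the linalool-type trisubstituted alkene.
3. The trans γ-lactone comes from acid lactonisation of a C5,C6-acetonide γ-hydroxy ester. The C8 epoxy ester comes from Yamaguchi acylation with an acid made by Sharpless epoxidation of tiglyl alcohol.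
4. The C7–C8 bond is cut to a linalool-derived β-hydroxy aldehyde (C8–C10, C1–C3, C14) and a glyceraldehyde-derived 2-(bromomethyl)acrylate (C5–C7, C11–C13), joined by an indium Barbier reaction.
5. Ring order: γ-lactone first (step 9), then ring A (oxepane) and ring B (oxepine) of the 11-oxabicyclo[4.4.1]undecene together in the final step.

Assumption: locants are germacranolide-style (C13H2=C11–C12(=O)–O–C6; C7 ring fusion; C8 acyloxy; C9H2; C10 quaternary ether carbon with CH3-14; C1H2; C2H2; C3H=C4–C15O2Me; C5 ether CH), ring A = O/C5–C10, ring B = O/C10/C1–C5, and (S)-(+)-linalool is bought in ≥98% ee (lower-ee lots are corrected at 12, where the minor series is a separable diastereomer).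

**Route**

Step 1
Reactants: 1 (S)-(+)-linalool [(3S)-3,7-dimethylocta-1,6-dien-3-ol]
Product: 3 (3S)-3,7-dimethyloct-6-ene-1,3-diol, via organoborane 2 (not isolated)
Conditions: 9-BBN (1.2 equiv), THF, 0 °C → rt; then 3 M NaOH, 30% H2O2, 0 °C → rt
Reagents that add atoms: 9-BBN, B1C2CCCC1CCC2 (atoms stay in 2 only); hydrogen peroxide, OO
Why: Hydroboration–oxidation: 9-BBN adds anti-Markovnikov to the monosubstituted vinyl group far faster than to the trisubstituted alkene, and C10 is not touched.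

Step 2
Reactants: 3 (3S)-3,7-dimethyloct-6-ene-1,3-diol
Product: 4 (3S)-3-hydroxy-3,7-dimethyloct-6-enal
Conditions: TEMPO (10 mol %), PhI(OAc)2 (1.1 equiv), CH2Cl2, rt; used crude
Reagents that add atoms: none
Why: Oxoammonium (TEMPO) oxidation is selective for the primary carbinol and stops at the aldehyde, leaving the tertiary alcohol, the alkene and C10 unchanged.

Step 3
Reactants: 5 (R)-2,2-dimethyl-1,3-dioxolane-4-carbaldehyde; 6 methyl acrylate
Product: 7 methyl 2-{[(4R)-2,2-dimethyl-1,3-dioxolan-4-yl](hydroxy)methyl}prop-2-enoate (both carbinol epimers)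
Conditions: DABCO (0.5 equiv), neat methyl acrylate (5 equiv), rt, 5 d
Reagents that add atoms: none
Why: Morita–Baylis–Hillman reaction; the new carbinol centre is irrelevant because step 4 destroys it, while the dioxolane centre (future C6) is retained.

Step 4
Reactants: 7 methyl 2-{[(4R)-2,2-dimethyl-1,3-dioxolan-4-yl](hydroxy)methyl}prop-2-enoate
Product: 8 methyl (2Z)-2-(bromomethyl)-3-[(4S)-2,2-dimethyl-1,3-dioxolan-4-yl]prop-2-enoate
Conditions: NBS (1.3 equiv), Me2S (1.5 equiv), CH2Cl2, 0 °C → rt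
Reagents that add atoms: N-bromosuccinimide, O=C1CCC(=O)N1Br
Why: Corey–Kim-type activation with SN2′ bromide delivery transposes the allylic system to the thermodynamically preferred (Z)-2-(bromomethyl)enoate under non-acidic conditions that spare the acetonide.

Step 5
Reactants: 9 (E)-2-methylbut-2-en-1-ol (tiglyl alcohol)
Product: 10 [(2R,3R)-2,3-dimethyloxiran-2-yl]methanol
Conditions: Ti(OiPr)4 (5 mol %), D-(−)-diisopropyl tartrate (6 mol %), t-BuOOH (2 equiv, isooctane), 4 Å MS, CH2Cl2, −20 °C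
Reagents that add atoms: tert-butyl hydroperoxide, CC(C)(C)OO
Why: Katsuki–Sharpless asymmetric epoxidation; the D-(−)-tartrate complex delivers oxygen to the alkene face that gives the (2R,3R) epoxide, and the E geometry fixes the two methyl groups cis.

Step 6
Reactants: 10 [(2R,3R)-2,3-dimethyloxiran-2-yl]methanol
Product: 11 (2S,3R)-2,3-dimethyloxirane-2-carboxylic acid
Conditions: RuCl3 hydrate (2 mol %), NaIO4 (2.5 equiv), MeCN/EtOAc/H2O, 0 °C → rt
Reagents that add atoms: sodium periodate, [Na+].[O-]I(=O)(=O)=O; water, O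
Why: RuO4-catalysed oxidation of the primary alcohol to the acid leaves both epoxide centres untouched (only the descriptor at C2 changes).

Step 7
Reactants: 4 (3S)-3-hydroxy-3,7-dimethyloct-6-enal; 8 methyl (2Z)-2-(bromomethyl)-3-[(4S)-2,2-dimethyl-1,3-dioxolan-4-yl]prop-2-enoate
Product: 12 methyl (3R,4R,6S)-3-[(4S)-2,2-dimethyl-1,3-dioxolan-4-yl]-4,6-dihydroxy-6,10-dimethyl-2-methylideneundec-9-enoate
Conditions: indium powder (1.5 equiv), THF/H2O (1:1), rt
Reagents that add atoms: none
Why: Indium Barbier 2-(alkoxycarbonyl)allylation: the allylindium reacts at its γ-carbon (C7) through a chair transition state in which the Z geometry places the dioxolanyl group axial (7,8-syn), and the aldehyde attacks C7 anti to the dioxolane C6–O bond with H6 eclipsing the alkene, giving (7R,8R); the neutral aqueous medium tolerates the free OH groups and does not lactonise the product.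

Step 8
Reactants: 12 methyl (3R,4R,6S)-3-[(4S)-2,2-dimethyl-1,3-dioxolan-4-yl]-4,6-dihydroxy-6,10-dimethyl-2-methylideneundec-9-enoate; 11 (2S,3R)-2,3-dimethyloxirane-2-carboxylic acid
Product: 14 methyl (3R,4R,6S)-3-[(4S)-2,2-dimethyl-1,3-dioxolan-4-yl]-4-{[(2S,3R)-2,3-dimethyloxirane-2-carbonyl]oxy}-6-hydroxy-6,10-dimethyl-2-methylideneundec-9-enoate, via mixed anhydride 13 (not isolated)
Conditions: 11, 2,4,6-trichlorobenzoyl chloride, Et3N, toluene, rt; then 12, DMAP, toluene, 0 °C → rt
Reagents that add atoms: 2,4,6-trichlorobenzoyl chloride, O=C(Cl)c1c(Cl)cc(Cl)cc1Cl (atoms stay in 13 only)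
Why: Yamaguchi esterification acylates the secondary C8–OH with retention and leaves the tertiary C10–OH free; blocking O8 here also prevents the unwanted lactone to C8 and the later 5-exo oxa-Michael from O8.

Step 9
Reactants: 14 (the acetonide ester from step 8)
Product: 16 (1R,3S)-3-hydroxy-1-[(2S,3R)-2-(hydroxymethyl)-4-methylidene-5-oxooxolan-3-yl]-3,7-dimethyloct-6-en-1-yl (2S,3R)-2,3-dimethyloxirane-2-carboxylate, via diol ester 15 (not isolated)
Conditions: AcOH/H2O (4:1), 45 °C; then PPTS (cat.), toluene, 50 °C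
Reagents that add atoms: none
Why: Mild acid hydrolysis of the acetonide followed by acid-catalysed lactonisation of the C6–OH onto the C12 methyl ester gives the trans-disubstituted γ-lactone, which is favoured over the δ-lactone through the primary C5–OH; the deactivated glycidic ester and the non-allylic tertiary alcohol tolerate these conditions.

Step 10
Reactants: 16 (the hydroxymethyl lactone from step 9)
Product: 17 (1R,3S)-1-[(2S,3R)-2-formyl-4-methylidene-5-oxooxolan-3-yl]-3-hydroxy-3,7-dimethyloct-6-en-1-yl (2S,3R)-2,3-dimethyloxirane-2-carboxylate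
Conditions: Dess–Martin periodinane (1.3 equiv), pyridine, CH2Cl2, 0 °C → rt; used directly
Reagents that add atoms: none
Why: Dess–Martin oxidation converts the only oxidisable carbinol (primary C5–OH) into the aldehyde under buffered conditions that preserve C6 and the epoxide.

Step 11
Reactants: 17 (the C5 aldehyde from step 10); 18 trimethyl phosphonoacetate
Product: 19 (1R,3S)-1-{(2S,3R)-2-[2-(dimethoxyphosphoryl)-3-methoxy-3-oxoprop-1-en-1-yl]-4-methylidene-5-oxooxolan-3-yl}-3-hydroxy-3,7-dimethyloct-6-en-1-yl (2S,3R)-2,3-dimethyloxirane-2-carboxylate (E/Z mixture)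
Conditions: piperidine (10 mol %), AcOH (20 mol %), 4 Å MS, toluene, rt → 40 °C
Reagents that add atoms: none
Why: Knoevenagel condensation of the electrophilic α-acyloxy aldehyde with the phosphonoacetate gives the doubly activated C5=C4 acceptor; its geometry is irrelevant and the trans-lactone is the thermodynamic C6 epimer.

Step 12
Reactants: 19 (the alkylidene phosphonoacetate from step 11)
Product: 21 (1R)-1-{(2S,3R)-2-[2-(dimethoxyphosphoryl)-3-methoxy-3-oxoprop-1-en-1-yl]-4-methylidene-5-oxooxolan-3-yl}-2-[(2S)-5-hydroxy-2-methyloxolan-2-yl]ethyl (2S,3R)-2,3-dimethyloxirane-2-carboxylate (lactol anomers), via ozonide 20 (not isolated)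
Conditions: O3, CH2Cl2, −78 °C (Sudan Red 7B end point); then Me2S, −78 °C → rt
Reagents that add atoms: ozone, [O-][O+]=O
Why: Ozonolysis cleaves only the electron-rich trisubstituted alkene (the two electron-poor alkenes react far more slowly), and the resulting C3 aldehyde is trapped by the C10–OH as the five-membered lactol.

Step 13
Reactants: 21 (the lactol from step 12)
Product: 23 CNP0240298.1 [the (5R,6S,7R,8R,10S) 5,10-epoxygermacra-3,11(13)-dien-6,12-olide with C15 methyl ester and 8-O-(2S,3R)-2,3-dimethyloxirane-2-carbonyl group], via oxepane phosphonate 22 (not isolated)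
Conditions: LiCl (5 equiv), DBU (1.5 equiv), 4 Å MS, MeCN (2 mM), 0 °C → rt
Reagents that add atoms: none
Why: Proposed new method: DBU deprotonates the lactol and the lactolate opens to the C10 tertiary alkoxide/C3 aldehyde tautomer; the alkoxide adds reversibly (7-exo-trig oxa-Michael, closing ring A) to the lithium-chelated alkylidene phosphonoacetate, and only the 2,7-cis oxepane, whose phosphonate carbanion can reach the C3 aldehyde, is drained irreversibly by intramolecular Horner–Wadsworth–Emmons olefination (closing ring B with the C3=C4 alkene), so C5 is set as R by this geometric requirement relative to the linalool-derived C10 while the trans adduct reverts by retro-Michael; the closest known reaction type is the tandem oxa-Michael/Horner–Wadsworth–Emmons annulation of lactols, hydroxy ketones or salicylaldehydes with 2-phosphonoacrylates that gives dihydrofurans, dihydropyrans and 2H-chromenes.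

**Compound list**
1 | (S)-(+)-linalool, (3S)-3,7-dimethylocta-1,6-dien-3-ol | C=C[C@](O)(C)CCC=C(C)C | starting material
2 | B-[(3R)-3-hydroxy-3,7-dimethyloct-6-en-1-yl]-9-borabicyclo[3.3.1]nonane | CC(C)=CCC[C@](C)(O)CCB1C2CCCC1CCC2 | intermediate
3 | (3S)-3,7-dimethyloct-6-ene-1,3-diol | OCC[C@](O)(C)CCC=C(C)C | intermediate
4 | (3S)-3-hydroxy-3,7-dimethyloct-6-enal | O=CC[C@](O)(C)CCC=C(C)C | intermediate
5 | (R)-2,2-dimethyl-1,3-dioxolane-4-carbaldehyde (D-glyceraldehyde acetonide) | CC1(C)OC[C@@H](O1)C=O | starting material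
6 | methyl acrylate | C=CC(=O)OC | starting material
7 | methyl 2-{[(4R)-2,2-dimethyl-1,3-dioxolan-4-yl](hydroxy)methyl}prop-2-enoate (carbinol epimers) | CC1(C)OC[C@@H](O1)C(O)C(=C)C(=O)OC | intermediate
8 | methyl (2Z)-2-(bromomethyl)-3-[(4S)-2,2-dimethyl-1,3-dioxolan-4-yl]prop-2-enoate | CC1(C)OC[C@@H](O1)/C=C(\CBr)C(=O)OC | intermediate
9 | (E)-2-methylbut-2-en-1-ol (tiglyl alcohol) | C/C=C(\C)CO | starting material
10 | [(2R,3R)-2,3-dimethyloxiran-2-yl]methanol | OC[C@@]1(C)O[C@@H]1C | intermediate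
11 | (2S,3R)-2,3-dimethyloxirane-2-carboxylic acid | OC(=O)[C@@]1(C)O[C@@H]1C | intermediate
12 | methyl (3R,4R,6S)-3-[(4S)-2,2-dimethyl-1,3-dioxolan-4-yl]-4,6-dihydroxy-6,10-dimethyl-2-methylideneundec-9-enoate | CC1(C)OC[C@@H](O1)[C@H](C(=C)C(=O)OC)[C@H](O)C[C@](O)(C)CCC=C(C)C | intermediate
13 | (2S,3R)-2,3-dimethyloxirane-2-carboxylic 2,4,6-trichlorobenzoic anhydride | O=C(OC(=O)[C@@]1(C)O[C@@H]1C)c1c(Cl)cc(Cl)cc1Cl | intermediate
14 | methyl (3R,4R,6S)-3-[(4S)-2,2-dimethyl-1,3-dioxolan-4-yl]-4-{[(2S,3R)-2,3-dimethyloxirane-2-carbonyl]oxy}-6-hydroxy-6,10-dimethyl-2-methylideneundec-9-enoate | CC1(C)OC[C@@H](O1)[C@H](C(=C)C(=O)OC)[C@H](OC(=O)[C@@]2(C)O[C@@H]2C)C[C@](O)(C)CCC=C(C)C | intermediate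
15 | methyl (3S,4R,6S)-3-[(1S)-1,2-dihydroxyethyl]-4-{[(2S,3R)-2,3-dimethyloxirane-2-carbonyl]oxy}-6-hydroxy-6,10-dimethyl-2-methylideneundec-9-enoate | OC[C@@H](O)[C@H](C(=C)C(=O)OC)[C@H](OC(=O)[C@@]1(C)O[C@@H]1C)C[C@](O)(C)CCC=C(C)C | intermediate
16 | (1R,3S)-3-hydroxy-1-[(2S,3R)-2-(hydroxymethyl)-4-methylidene-5-oxooxolan-3-yl]-3,7-dimethyloct-6-en-1-yl (2S,3R)-2,3-dimethyloxirane-2-carboxylate | C=C1C(=O)O[C@H](CO)[C@H]1[C@H](OC(=O)[C@@]1(C)O[C@@H]1C)C[C@](O)(C)CCC=C(C)C | intermediate
17 | (1R,3S)-1-[(2S,3R)-2-formyl-4-methylidene-5-oxooxolan-3-yl]-3-hydroxy-3,7-dimethyloct-6-en-1-yl (2S,3R)-2,3-dimethyloxirane-2-carboxylate | C=C1C(=O)O[C@H](C=O)[C@H]1[C@H](OC(=O)[C@@]1(C)O[C@@H]1C)C[C@](O)(C)CCC=C(C)C | intermediate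
18 | trimethyl phosphonoacetate, methyl 2-(dimethoxyphosphoryl)acetate | COC(=O)CP(=O)(OC)OC | starting material
19 | (1R,3S)-1-{(2S,3R)-2-[2-(dimethoxyphosphoryl)-3-methoxy-3-oxoprop-1-en-1-yl]-4-methylidene-5-oxooxolan-3-yl}-3-hydroxy-3,7-dimethyloct-6-en-1-yl (2S,3R)-2,3-dimethyloxirane-2-carboxylate (E/Z mixture) | C=C1C(=O)O[C@H](C=C(C(=O)OC)P(=O)(OC)OC)[C@H]1[C@H](OC(=O)[C@@]1(C)O[C@@H]1C)C[C@](O)(C)CCC=C(C)C | intermediate
20 | 1,2,4-trioxolane (secondary ozonide) of the C3=C(CH3)2 alkene of 19 | C=C1C(=O)O[C@H](C=C(C(=O)OC)P(=O)(OC)OC)[C@H]1[C@H](OC(=O)[C@@]1(C)O[C@@H]1C)C[C@](O)(C)CCC1OOC(C)(C)O1 | intermediate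
21 | (1R)-1-{(2S,3R)-2-[2-(dimethoxyphosphoryl)-3-methoxy-3-oxoprop-1-en-1-yl]-4-methylidene-5-oxooxolan-3-yl}-2-[(2S)-5-hydroxy-2-methyloxolan-2-yl]ethyl (2S,3R)-2,3-dimethyloxirane-2-carboxylate (lactol anomers) | C=C1C(=O)O[C@H](C=C(C(=O)OC)P(=O)(OC)OC)[C@H]1[C@H](OC(=O)[C@@]1(C)O[C@@H]1C)C[C@]1(C)CCC(O)O1 | intermediate
22 | ring-A oxa-Michael adduct: 2,7-cis oxepane (C5–O–C10 closed, lactone and C8 ester as in 23) with CH[P(O)(OMe)2]CO2Me at C5 and methyl plus 3-oxopropyl at C10; (5S,6S,7R,8R,10S), C4 unassigned; reacts as its carbanion | C=C1C(=O)O[C@H]2[C@H]1[C@H](OC(=O)[C@@]1(C)O[C@@H]1C)C[C@](C)(CCC=O)O[C@@H]2C(C(=O)OC)P(=O)(OC)OC | intermediate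
23 | CNP0240298.1: (5R,6S,7R,8R,10S) 5,10-epoxygermacra-3,11(13)-dien-6,12-olide, C15 methyl ester, 8-O-[(2S,3R)-2,3-dimethyloxirane-2-carbonyl] | C=C1C(=O)O[C@H]2[C@H]1[C@H](OC(=O)[C@@]1(C)O[C@@H]1C)C[C@]1(C)CCC=C(C(=O)OC)[C@H]2O1 | target

**Step count**
Total: 13 steps. Longest linear sequence: 9 steps (1, 2, 7, 8, 9, 10, 11, 12, 13).

**Steps most likely to fail, with fallbacks**

Step 13 (double ring closure). The 7-exo oxa-Michael addition of a tertiary alkoxide is thermodynamically weak. It competes with γ-deprotonation at C6 and with isomerisation of the α-methylene lactone. The fallback sets out from 19 and comes back to the route at 23. Compound 19 is stirred with paraformaldehyde and K2CO3 in THF: the reversible oxa-Michael addition of the free C10–OH gives the cis-oxepane phosphonoacetate F1, whose carbanion is trapped by formaldehyde in an intermolecular Horner–Wadsworth–Emmons methylenation to give the ring-A acrylate F2 (C4=CH2). Ring-closing metathesis of F2 with the second-generation Hoveyda–Grubbs catalyst (toluene, 80 °C, 1 mM) between the acrylate and the 2-methylprop-1-enyl terminus then closes ring B to give 23. Ring B is thus made by metathesis and no aldehyde or lactol is needed.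

Step 7 (Barbier coupling). The syn/anti ratio at C8 and the stability of the β-hydroxy aldehyde 4 are uncertain. The fallback sets out from 4 and 8 and comes back at 14. The C8 epimer of 12, methyl (3R,4S,6S)-3-[(4S)-2,2-dimethyl-1,3-dioxolan-4-yl]-4,6-dihydroxy-6,10-dimethyl-2-methylideneundec-9-enoate F3, has the same C6 and C7 configuration because the dioxolane governs the face of C7. Whether F3 is the minor or the major adduct, it is esterified with acid 11 under Mitsunobu conditions (PPh3, DIAD, toluene, 0 °C → rt). This inverts C8 while installing the epoxy ester and gives 14 directly, replacing step 8 for that material. The fallback does not correct a wrong facial selectivity at C7.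

Step 11 (Knoevenagel). The α-acyloxy aldehyde 17 is epimerisable, and the amine catalyst can add to the α-methylene lactone. The fallback sets out from 17 and comes back at 19. Wittig olefination of 17 with methyl bromo(triphenyl-λ5-phosphanylidene)acetate (CH2Cl2, rt, no amine or acid) gives the α-bromo enoate F4. Hirao coupling of F4 with dimethyl phosphite (Pd(PPh3)4 cat., Et3N, toluene, 70 °C) forms the C4–P bond and gives 19.

**Further compounds**
F1 | step 13 | 2,7-cis oxepane phosphonoacetate: as 22 but with the 4-methylpent-3-enyl chain at C10 instead of 3-oxopropyl | C=C1C(=O)O[C@H]2[C@H]1[C@H](OC(=O)[C@@]1(C)O[C@@H]1C)C[C@](C)(CCC=C(C)C)O[C@@H]2C(C(=O)OC)P(=O)(OC)OC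
F2 | step 13 | ring-A acrylate: as F1 but with C(=CH2)CO2Me at C5 in place of the phosphonoacetate unit; (5R,6S,7R,8R,10S) | C=C1C(=O)O[C@H]2[C@H]1[C@H](OC(=O)[C@@]1(C)O[C@@H]1C)C[C@](C)(CCC=C(C)C)O[C@@H]2C(=C)C(=O)OC
F3 | step 7 | methyl (3R,4S,6S)-3-[(4S)-2,2-dimethyl-1,3-dioxolan-4-yl]-4,6-dihydroxy-6,10-dimethyl-2-methylideneundec-9-enoate (C8 epimer of 12) | CC1(C)OC[C@@H](O1)[C@H](C(=C)C(=O)OC)[C@@H](O)C[C@](O)(C)CCC=C(C)C
F4 | step 11 | (1R,3S)-1-[(2S,3R)-2-(2-bromo-3-methoxy-3-oxoprop-1-en-1-yl)-4-methylidene-5-oxooxolan-3-yl]-3-hydroxy-3,7-dimethyloct-6-en-1-yl (2S,3R)-2,3-dimethyloxirane-2-carboxylate | C=C1C(=O)O[C@H](C=C(Br)C(=O)OC)[C@H]1[C@H](OC(=O)[C@@]1(C)O[C@@H]1C)C[C@](O)(C)CCC=C(C)C
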